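Locants follow chroman-2-one numbering, unprimed for the 5,7-dihydroxy half and primed for the 5,6,7,8-tetrahydroxy half; the halves are joined C3–C3' and each is 3,4-cis (3S,4R,3'S,4'R).
Retrosynthesis: the six O-methyl groups and the hydroquinone level go last; C4'–C4a' and O1'–C2' are then cut together, leaving a hydroxyquinone and an arylidene acid that already holds the unprimed lactone. The arylidene C=C (Stobbe), the C3–CH2 bond (enolate alkylation) and the C4–aryl bond (rhodium-catalysed 1,4-addition) lead back to 5,7-dimethoxycoumarin.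
Enabling feature: the benzene ring C4a'/C5'/C6'/C7'/C8'/C8a' is a hydroquinone; two electrons higher it is a 2-hydroxy-1,4-benzoquinone whose single unsubstituted ring carbon (later C4a') is the carbon end of a vinylogous acid and sits next to the hydroxyl that becomes O1'.
Forward order: the unprimed pyranone is present from the start; the C4 aryl group, the C3 side chain and the C3 configuration follow; the primed pyranone closes in the key step as a pyranoquinone; reduction and demethylation finish.
Stereochemistry: C4 from the chiral rhodium catalyst; C3 from kinetic protonation anti to the C4 aryl group; C4' and C3' relayed from C3/C4 by allylic 1,3-strain in the acylammonium ion, supported by the chiral isothiourea.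

Key step: step 7

Assumption: the usual facial sense of (2S,3R)-HyperBTM (attack anti to its C2-phenyl group on the s-cis acylammonium ion) is taken to coincide with the substrate bias (matched pair); 5,7-dimethoxycoumarin and 2,3-dimethoxy-1,4-benzoquinone are taken as purchasable.

**Route**

Step 1
Reactants: 1 5,7-dimethoxycoumarin (5,7-dimethoxy-2H-chromen-2-one); 2 4-methoxyphenylboronic acid
Product: 3 (R)-5,7-dimethoxy-4-(4-methoxyphenyl)chroman-2-one
Conditions: Rh(acac)(C2H4)2 (3 mol%), (R)-SEGPHOS [(R)-5,5'-bis(diphenylphosphino)-4,4'-bi-1,3-benzodioxole], dioxane/H2O, 60 °C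
Reagents that add atoms: none
Why: Hayashi–Miyaura rhodium-catalysed asymmetric 1,4-addition of an arylboronic acid to a coumarin, in which the aryl–rhodium species inserts the C3=C4 bond on the face left open by the ligand (expected to set C4 as R by analogy with other 4-arylchroman-2-ones) and water releases the lactone.

Step 2
Reactants: 3 (R)-5,7-dimethoxy-4-(4-methoxyphenyl)chroman-2-one; 4 methyl bromoacetate
Product: 6 methyl 2-[(3S,4R)-5,7-dimethoxy-4-(4-methoxyphenyl)-2-oxochroman-3-yl]acetate (3,4-trans), via lithium lactone enolate 5 (not isolated)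
Conditions: LiN(SiMe3)2, THF, −78 °C; then 4, −78 to −40 °C
Reagents that add atoms: none
Why: SN2 alkylation of a lithium lactone enolate with an α-bromo ester at a temperature where the aryl ester enolate is stable; the electrophile should enter anti to the C4 aryl group (trans), a C3 configuration that is not needed later because C3 is reset in step 4.

Step 3
Reactants: 6 methyl 2-[(3S,4R)-5,7-dimethoxy-4-(4-methoxyphenyl)-2-oxochroman-3-yl]acetate; 7 4-methoxybenzaldehyde
Product: 11 (E)-2-[(3RS,4R)-5,7-dimethoxy-4-(4-methoxyphenyl)-2-oxochroman-3-yl]-3-(4-methoxyphenyl)acrylic acid (C3 epimers), via ring-opened phenol diester 8 (not isolated), via Stobbe half-ester 9 (not isolated), via hydroxy diacid 10 (not isolated)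
Conditions: NaOMe, MeOH, 65 °C; then aq. NaOH, 65 °C; then aq. HCl; TsOH·H2O (cat.), toluene, 60 °C
Reagents that add atoms: sodium hydroxide, [Na+].[OH-]
Why: Stobbe condensation of a 2-substituted succinate, which reacts at the unsubstituted methylene through the paraconate lactone and E1cB opening to give the E-arylidene half-ester; methoxide first opens the aryl lactone to the phenoxide diester, hydroxide cleaves the remaining methyl ester, and acid recloses the six-membered aryl lactone from the 2-hydroxyaryl acid (the acrylic acid would need a seven-membered ring), with C4 untouched and C3 left as a mixture.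

Step 4
Reactants: 11 (E)-2-[(3RS,4R)-5,7-dimethoxy-4-(4-methoxyphenyl)-2-oxochroman-3-yl]-3-(4-methoxyphenyl)acrylic acid
Product: 13 (E)-2-[(3S,4R)-5,7-dimethoxy-4-(4-methoxyphenyl)-2-oxochroman-3-yl]-3-(4-methoxyphenyl)acrylic acid (3,4-cis), via dilithium carboxylate enolate 12 (not isolated)
Conditions: LiN(SiMe3)2 (2.2 equiv), THF, −78 °C; then t-BuCO2H, −78 °C; aq. HCl work-up
Reagents that add atoms: none
Why: Kinetic protonation of a lactone enolate (contra-thermodynamic epimerisation): C3 is planar in the dianion, the C4 aryl group is held pseudoaxial by the peri 5-methoxy group and covers one face, and the bulky acid should deliver the proton to the α-carbon from the other face, which leaves the side chain cis to the aryl group (3S).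

Step 5
Reactants: 14 2,3-dimethoxy-1,4-benzoquinone
Product: 15 5,6-dimethoxybenzene-1,2,4-triyl triacetate (1,2,4-triacetoxy-5,6-dimethoxybenzene)
Conditions: Ac2O, BF3·OEt2 (cat.), 40 °C
Reagents that add atoms: acetic anhydride, CC(=O)OC(C)=O
Why: Thiele–Winter acetoxylation, that is acid-catalysed conjugate addition of acetate to the unsubstituted enone carbon followed by enolisation and peracetylation; the two unsubstituted ring carbons are equivalent, so one regioisomer results.

Step 6
Reactants: 15 5,6-dimethoxybenzene-1,2,4-triyl triacetate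
Product: 17 2-hydroxy-5,6-dimethoxy-1,4-benzoquinone, via benzenetriol 16 (not isolated)
Conditions: HCl (cat.), MeOH, 65 °C, argon; then FeCl3, H2O, 0 °C
Reagents that add atoms: none
Why: Acid-catalysed methanolysis of the three aryl acetates frees the air-sensitive benzenetriol, which FeCl3 oxidises at once to the para-quinone tautomer, the standard second half of the Thiele–Winter route to hydroxyquinones.

Step 7
Reactants: 13 (E)-2-[(3S,4R)-5,7-dimethoxy-4-(4-methoxyphenyl)-2-oxochroman-3-yl]-3-(4-methoxyphenyl)acrylic acid; 17 2-hydroxy-5,6-dimethoxy-1,4-benzoquinone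
Product: 19 (3S,4R)-3-[(3S,4R)-5,7-dimethoxy-4-(4-methoxyphenyl)-2-oxochroman-3-yl]-6,7-dimethoxy-4-(4-methoxyphenyl)-3,4-dihydro-2H-chromene-2,5,8-trione, via acid chloride 18 (not isolated)
Conditions: 1-chloro-N,N,2-trimethylprop-1-en-1-amine, CH2Cl2, 0 °C to rt; then 17, (2S,3R)-3-isopropyl-2-phenyl-3,4-dihydro-2H-benzo[4,5]thiazolo[3,2-a]pyrimidine (HyperBTM, 20 mol%), 2,6-lutidine, CH2Cl2, −40 °C to rt
Reagents that add atoms: none
Why: Proposed new method: acid chloride 18 acylates the isothiourea nitrogen to give an α,β-unsaturated acylammonium ion, the lutidine-generated anion of the vinylogous acid 17 adds through its only C–H carbon to C4' (Michael addition), the ammonium enolate is protonated at C3', and the quinone hydroxyl then attacks the acylammonium carbonyl C2' in a 6-exo-trig lactonisation that closes the primed pyranone and frees the catalyst. The closest known reaction type is the isothiourea- or carbene-catalysed Michael addition–lactonisation of 2-hydroxy-1,4-naphthoquinone and of 1,3-dicarbonyl compounds with β-aryl acylammonium or acylazolium ions, which has not been shown for an α-branched acceptor. C4' (R) is controlled by allylic 1,3-strain: the aryl group cis to C3 on the alkene keeps the C3–H bond in the alkene plane, so the nucleophile enters past the flat lactone carbonyl and anti to the C4 diarylmethine, the same face that the phenyl group of the catalyst leaves open. C3' (S, cis to the C4' aryl group) is controlled by kinetic protonation of the ammonium enolate on the face away from the quinone ring just attached at C4' in its strain-minimised rotamer. The step needs C- over O-attack and conjugate over direct addition, which the single nucleophilic carbon of 17 and the reversibility of O-acylation provide, and it needs the labile C3–H to survive, for which the weak base 2,6-lutidine (strong enough for the acidic hydroxyquinone only) and low temperature are chosen.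

Step 8
Reactants: 19 (3S,4R)-3-[(3S,4R)-5,7-dimethoxy-4-(4-methoxyphenyl)-2-oxochroman-3-yl]-6,7-dimethoxy-4-(4-methoxyphenyl)-3,4-dihydro-2H-chromene-2,5,8-trione
Product: 20 (3S,4R)-3-[(3S,4R)-5,7-dimethoxy-4-(4-methoxyphenyl)-2-oxochroman-3-yl]-5,8-dihydroxy-6,7-dimethoxy-4-(4-methoxyphenyl)chroman-2-one
Conditions: Na2S2O4, EtOAc/H2O, rt, argon
Reagents that add atoms: none
Why: Dithionite reduction of a quinone to its hydroquinone by two-electron transfer in a two-phase system, fast enough to outrun hydrolysis of the acyloxyquinone lactone and without effect on lactones, aryl ethers or the four stereocentres.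

Step 9
Reactants: 20 (3S,4R)-3-[(3S,4R)-5,7-dimethoxy-4-(4-methoxyphenyl)-2-oxochroman-3-yl]-5,8-dihydroxy-6,7-dimethoxy-4-(4-methoxyphenyl)chroman-2-one
Product: 21 (3S,4R)-3-[(3S,4R)-5,7-dihydroxy-4-(4-hydroxyphenyl)-2-oxochroman-3-yl]-5,6,7,8-tetrahydroxy-4-(4-hydroxyphenyl)chroman-2-one (CNP0064734.1)
Conditions: BBr3, CH2Cl2, −78 °C to rt, argon; then degassed H2O, 0 °C
Reagents that add atoms: none
Why: Lewis acid cleavage of the six aryl methyl ethers with BBr3 (aryloxyborane formation with SN2 loss of bromomethane, then hydrolysis), a standard last step for polyphenolic 4-aryl-dihydrocoumarins that should leave the aryl lactones and the C–H stereocentres intact when kept cold, acidic and oxygen-free.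

**Compound list**

1 | 5,7-dimethoxycoumarin (5,7-dimethoxy-2H-chromen-2-one) | O=C1C=Cc2c(OC)cc(OC)cc2O1 | starting material
2 | 4-methoxyphenylboronic acid | COc1ccc(B(O)O)cc1 | starting material
3 | (R)-5,7-dimethoxy-4-(4-methoxyphenyl)chroman-2-one | O=C1Oc2cc(OC)cc(OC)c2[C@@H](c2ccc(OC)cc2)C1 | intermediate
4 | methyl bromoacetate | COC(=O)CBr | starting material
5 | lithium (R)-5,7-dimethoxy-4-(4-methoxyphenyl)-4H-chromen-2-olate (lithium enolate of 3, formed in the flask) | [Li+].[O-]C1=C[C@H](c2ccc(OC)cc2)c2c(OC)cc(OC)cc2O1 | intermediate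
6 | methyl 2-[(3S,4R)-5,7-dimethoxy-4-(4-methoxyphenyl)-2-oxochroman-3-yl]acetate (3,4-trans) | O=C1Oc2cc(OC)cc(OC)c2[C@@H](c2ccc(OC)cc2)[C@@H]1CC(=O)OC | intermediate
7 | 4-methoxybenzaldehyde | COc1ccc(C=O)cc1 | starting material
8 | dimethyl 2-[(R)-(2-hydroxy-4,6-dimethoxyphenyl)(4-methoxyphenyl)methyl]succinate (C2 epimers; sodium phenoxide in the flask) | COC(=O)CC(C(=O)OC)[C@H](c1ccc(OC)cc1)c1c(O)cc(OC)cc1OC | intermediate
9 | (E)-2-[(R)-(2-hydroxy-4,6-dimethoxyphenyl)(4-methoxyphenyl)methyl]-3-(methoxycarbonyl)-4-(4-methoxyphenyl)but-3-enoic acid (C2 epimers; sodium salts in the flask) | OC(=O)C([C@H](c1ccc(OC)cc1)c1c(O)cc(OC)cc1OC)/C(=C\c1ccc(OC)cc1)C(=O)OC | intermediate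
10 | (E)-2-[(R)-(2-hydroxy-4,6-dimethoxyphenyl)(4-methoxyphenyl)methyl]-3-(4-methoxybenzylidene)succinic acid (C2 epimers, formed in the flask) | OC(=O)C([C@H](c1ccc(OC)cc1)c1c(O)cc(OC)cc1OC)/C(=C\c1ccc(OC)cc1)C(=O)O | intermediate
11 | (E)-2-[(3RS,4R)-5,7-dimethoxy-4-(4-methoxyphenyl)-2-oxochroman-3-yl]-3-(4-methoxyphenyl)acrylic acid (C3 epimers) | O=C1Oc2cc(OC)cc(OC)c2[C@@H](c2ccc(OC)cc2)C1/C(=C\c1ccc(OC)cc1)C(=O)O | intermediate
12 | dilithium salt of 11: lithium carboxylate and lithium lactone enolate, 4R, E alkene (formed in the flask) | [Li+].[Li+].[O-]C1=C(/C(=C\c2ccc(OC)cc2)C(=O)[O-])[C@H](c2ccc(OC)cc2)c2c(OC)cc(OC)cc2O1 | intermediate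
13 | (E)-2-[(3S,4R)-5,7-dimethoxy-4-(4-methoxyphenyl)-2-oxochroman-3-yl]-3-(4-methoxyphenyl)acrylic acid (3,4-cis) | O=C1Oc2cc(OC)cc(OC)c2[C@@H](c2ccc(OC)cc2)[C@H]1/C(=C\c1ccc(OC)cc1)C(=O)O | intermediate
14 | 2,3-dimethoxy-1,4-benzoquinone | COC1=C(OC)C(=O)C=CC1=O | starting material
15 | 5,6-dimethoxybenzene-1,2,4-triyl triacetate | CC(=O)Oc1cc(OC(C)=O)c(OC)c(OC)c1OC(C)=O | intermediate
16 | 5,6-dimethoxybenzene-1,2,4-triol (formed in the flask) | Oc1cc(O)c(OC)c(OC)c1O | intermediate
17 | 2-hydroxy-5,6-dimethoxy-1,4-benzoquinone | COC1=C(OC)C(=O)C(O)=CC1=O | intermediate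
18 | (E)-2-[(3S,4R)-5,7-dimethoxy-4-(4-methoxyphenyl)-2-oxochroman-3-yl]-3-(4-methoxyphenyl)acryloyl chloride (formed in the flask) | O=C1Oc2cc(OC)cc(OC)c2[C@@H](c2ccc(OC)cc2)[C@H]1/C(=C\c1ccc(OC)cc1)C(=O)Cl | intermediate
19 | (3S,4R)-3-[(3S,4R)-5,7-dimethoxy-4-(4-methoxyphenyl)-2-oxochroman-3-yl]-6,7-dimethoxy-4-(4-methoxyphenyl)-3,4-dihydro-2H-chromene-2,5,8-trione | O=C1Oc2cc(OC)cc(OC)c2[C@@H](c2ccc(OC)cc2)[C@H]1[C@H]1C(=O)OC2=C([C@H]1c1ccc(OC)cc1)C(=O)C(OC)=C(OC)C2=O | intermediate
20 | (3S,4R)-3-[(3S,4R)-5,7-dimethoxy-4-(4-methoxyphenyl)-2-oxochroman-3-yl]-5,8-dihydroxy-6,7-dimethoxy-4-(4-methoxyphenyl)chroman-2-one | O=C1Oc2cc(OC)cc(OC)c2[C@@H](c2ccc(OC)cc2)[C@H]1[C@H]1C(=O)Oc2c(O)c(OC)c(OC)c(O)c2[C@H]1c1ccc(OC)cc1 | intermediate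
21 | (3S,4R)-3-[(3S,4R)-5,7-dihydroxy-4-(4-hydroxyphenyl)-2-oxochroman-3-yl]-5,6,7,8-tetrahydroxy-4-(4-hydroxyphenyl)chroman-2-one | O=C1Oc2cc(O)cc(O)c2[C@@H](c2ccc(O)cc2)[C@H]1[C@H]1C(=O)Oc2c(O)c(O)c(O)c(O)c2[C@H]1c1ccc(O)cc1 | target

**Count and risks**

Total step count: 9. Longest linear sequence: 7 steps (steps 1, 2, 3, 4, 7, 8, 9); steps 5 and 6 form the second branch.

Steps most likely to fail:

1. The key annulation, step 7, is the largest risk. The α-branch may twist the acylammonium ion out of conjugation so that conjugate addition does not turn over. Deprotonation at C3 may cause epimerisation or alkene migration. Reversible opening of the acyloxyquinone lactone by the catalyst may erode C3', and catalyst and substrate may prefer opposite faces. The fallback uses known chemistry and sets out from 13 and benzenetriol 16, taken as the crude methanolysis product of step 6 before the FeCl3 oxidation and kept under argon. The two are combined in CF3CO2H/CH2Cl2 under argon in a Friedel–Crafts hydroarylation followed by lactonisation, the acid-mediated phenol–cinnamic acid annulation that is the classical route to 4-aryl-3,4-dihydrocoumarins. The only free ring carbon of 16 attacks C4' and a flanking hydroxyl closes the lactone, which should give 20 directly, where the route is rejoined. Closure through the other flanking hydroxyl would give the regioisomeric lactone (3S,4R)-3-[(3S,4R)-5,7-dimethoxy-4-(4-methoxyphenyl)-2-oxochroman-3-yl]-5,6-dihydroxy-7,8-dimethoxy-4-(4-methoxyphenyl)chroman-2-one F1, and step 9 would convert F1 into 21 as well, because full demethylation makes the two lactone regioisomers identical. No base is present, so C3 is not exposed to deprotonation; face selection then rests on the allylic-strain relay alone, and diastereomers may have to be separated.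

2. In step 3 the condensation may stall at the aldol or paraconate stage on the hindered succinate, the diester may self-condense, or relactonisation may be incomplete. The fallback forms the C3–Cα bond by cross-coupling instead of building the alkene by condensation, and sets out from 3. Silylation of its enolate (LiN(SiMe3)2, Me3SiCl, THF, −78 °C) would give [(4R)-5,7-dimethoxy-4-(4-methoxyphenyl)-4H-chromen-2-yl]oxy(trimethyl)silane F2. Palladium-catalysed α-alkenylation of this silyl ketene acetal (Pd(dba)2, P(t-Bu)3, ZnF2, DMF) would use as partner tert-butyl (Z)-2-bromo-3-(4-methoxyphenyl)acrylate F3, made from 7 by Wittig olefination with Ph3P=C(Br)CO2t-Bu. The coupling should proceed with retention of alkene geometry to tert-butyl (E)-2-[(3RS,4R)-5,7-dimethoxy-4-(4-methoxyphenyl)-2-oxochroman-3-yl]-3-(4-methoxyphenyl)acrylate F4. CF3CO2H then removes the tert-butyl group from F4 without touching the aryl lactone and returns 11, where the route is rejoined.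

3. In step 4 the protonation may show poor facial selectivity, may occur at the γ-carbon (alkene migration), or the aryl ester enolate may open to a ketene on warming. The fallback replaces kinetic by thermodynamic control and sets out from 11. C3 is equilibrated with DBU (1.5 equiv, the first equivalent being taken up by the carboxylic acid) in toluene at rt. After acidification the cis acid is separated by chromatography or crystallisation, and the trans isomer is returned to the equilibration. It rejoins the route at 13 and makes no new compound.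

Further compounds
F1 | step 7 | (3S,4R)-3-[(3S,4R)-5,7-dimethoxy-4-(4-methoxyphenyl)-2-oxochroman-3-yl]-5,6-dihydroxy-7,8-dimethoxy-4-(4-methoxyphenyl)chroman-2-one | O=C1Oc2cc(OC)cc(OC)c2[C@@H](c2ccc(OC)cc2)[C@H]1[C@H]1C(=O)Oc2c(OC)c(OC)c(O)c(O)c2[C@H]1c1ccc(OC)cc1
F2 | step 3 | [(4R)-5,7-dimethoxy-4-(4-methoxyphenyl)-4H-chromen-2-yl]oxy(trimethyl)silane | C[Si](C)(C)OC1=C[C@H](c2ccc(OC)cc2)c2c(OC)cc(OC)cc2O1
F3 | step 3 | tert-butyl (Z)-2-bromo-3-(4-methoxyphenyl)acrylate | CC(C)(C)OC(=O)/C(Br)=C/c1ccc(OC)cc1
F4 | step 3 | tert-butyl (E)-2-[(3RS,4R)-5,7-dimethoxy-4-(4-methoxyphenyl)-2-oxochroman-3-yl]-3-(4-methoxyphenyl)acrylate | O=C1Oc2cc(OC)cc(OC)c2[C@@H](c2ccc(OC)cc2)C1/C(=C\c1ccc(OC)cc1)C(=O)OC(C)(C)C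
F0 | step 4 | none | none
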